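All runs were computed for substances that don't exist.

Do not read a late ratio of isomer of the product to target as the split of the reaction. That ratio has target in its denominator, and in the alder run target falls from 48.4% to 44.2% while substrate is still being consumed. The flask carries the oak run on to the asked time; the alder run had less free catalyst.

all flasks: substrate 0.10 M

|  | free catalyst | remark | time |
|---|---|---|---|
| oak | 0.32 mol% | the very flask that is asked about, followed so far |  |
| alder | 0.21 mol% | run made earlier |  |
| flask | 0.32 mol% |  | 25 h |

| run | time / h | isomer of the product / % | target / % | substrate / % |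
|---|---|---|---|---|
| oak | 0.667 | 0.3 | 13.1 | 84.5 |
| oak | 1.00 | 0.2 | 18.6 | 78.7 |
| oak | 1.33 | 0.4 | 23.6 | 74.2 |
| oak | 2.00 | 0.2 | 30.8 | 65.8 |
| oak | 3.00 | 1.1 | 39.0 | 56.0 |
| oak | 5.00 | 1.3 | 48.0 | 43.7 |
| oak | 8.00 | 1.1 | 53.5 | 32.9 |
| alder | 2.50 | 0.5 | 26.9 | 70.5 |
| alder | 5.00 | 0.7 | 39.2 | 54.1 |
| alder | 8.00 | 1.0 | 46.1 | 42.4 |
| alder | 10.0 | 0.9 | 47.4 | 36.9 |
| alder | 12.0 | 1.4 | 48.4 | 32.0 |
| alder | 15.0 | 1.5 | 46.7 | 27.5 |
| alder | 20.0 | 1.1 | 44.2 | 21.8 |

(readings scatter by 0.3 percentage points)

1. share of isomer of the product in isomer of the product plus target at 5.0 min
2. share of isomer of the product in isomer of the product plus target at 25 h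
3. which of isomer of the product and target there is more of at 25 h

Reckon first the split f = 1.87%, the isomer of the product found per substrate consumed (a selectivity), pooled over the latest readings since each carries a scatter of 0.3 percentage points. Object that the catalyst might shift it. But the oak readings give 1.94% and the alder readings 1.83%, so keep one f, and expect it as the share at 5.0 min.

For the end, let A be the substrate. Its reciprocal rises in the oak run with slope s = 0.255 /h, which puts A at 13.6% at 25 h. Object that this runs past the last oak reading. But the alder slope reads 0.171 /h at 10.0 h and 0.179 /h at 20.0 h, so keep the line. The isomer then stands at f(1−A) = 1.62%.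

Target needs another reckoning. Between 15.0 h and 20.0 h the alder run loses substrate and target together, which reads as a first-order loss λ = 0.0361 /h into something unseen. Step the last oak reading forward with λ on the mean target: this gives 43.2%, hence a share of 3.61%, with target ahead.

The forecast, calling the isomer “a minor parallel product that is roughly stable”, says 1.8% and 3.2% with target ahead, a little below my two shares. The flask gives 1.78% and 3.71%, with target ahead at 40.2% against 1.55%.

    substrate ⇌ other conformer, settled at all times (K = 0.0190)
    substrate + free catalyst → free catalyst + target (k = 0.210 /M/s)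
    free catalyst + other conformer → free catalyst + isomer of the product (k = 0.200 /M/s)
    target → over-reaction product (k = 1.10 × 10⁻⁵ /s)
    2 free catalyst → spent catalyst (k = 0.0970 /M/s)

The share in the flask is 3.71% because the reading is taken at 25 h and not at ten times that time: left for 250 h, the flask shows a share of 90.6%, with 0.183% of target against 1.75% of isomer of the product. Use f on what the substrate left at 25 h allows: with 13% left in the flask it gives 1.63% of isomer of the product, and the flask holds 1.55%. In the neighbour flask at 0.025 M, with 38% of substrate left, f gives 1.16% of isomer of the product, and that flask holds 1.09%.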